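## The problem

Compound 19 is the 5,5'-linked dimer of 2-hydroxy-3-methyl-6-[2-(2-methoxyphenyl)ethyl]-1,4-benzoquinone, with each quinone ring numbered here C1 (the C=O next to the side-chain carbon), C2 (C–OH), C3 (C–CH3), C4 (C=O), C5 (the carbon of the inter-ring bond) and C6 (the carbon bearing CH2CH2Ar, Ar = 2-methoxyphenyl). All six positions of both rings are substituted, and the C5–C5' bond joins the rings between four ortho neighbours (two carbonyls and two arylethyl chains), so it is the hard bond: a late coupling of two hexasubstituted arenes would be slow and unselective. There is no stereocentre; the hindered C5–C5' axis is the only stereogenic element, the target leaves it undefined, and it is made as the racemate, so no element of the route has to control another. The 2-hydroxy-1,4-quinones are acidic, electrophilic and easily reduced and should appear only in the last step. The two anisole methyl ethers must survive to the end, which rules out carrying the ring oxygens as methyl ethers, and the anisole rings are open to electrophilic halogenation. The enabling feature is that in each ring the chain CH3–C3–C4(=O)–C5=C6 is an ethyl enone whose β-carbon C6 carries the side chain, that the missing atoms C1 and C2 are two carbons of a malonate, and that the two enones share the C5–C5' bond. Both rings can therefore be grown at once on a symmetric bis-enone, and the congested bond can be made while C5 is still an unhindered alkenyl carbon.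

## Retrosynthesis

**19 to 18.** The oxygen at C1 of each ring is removed first. A 2-hydroxy-1,4-quinone is the oxidation product of a 2-methylresorcinol with a free position para to one hydroxyl, so 19 goes back to the bis-resorcinol 18 with C1–H. Against carrying a hydroquinone through the synthesis, this needs no O-protecting group that would later have to be told apart from the anisole ethers. The forward step must oxidise only C1 of both rings and leave the anisole rings alone.

**18 to 16 to 13.** Each resorcinol ring is a dehydrogenated cyclohexane-1,3-dione. Putting a methoxycarbonyl group back on C1 gives the bis-resorcylate 16, and adding two hydrogens per ring gives the bis(2,4-dioxocyclohexanecarboxylate) 13. The ester is kept through the aromatisation on purpose: with CO2CH3 on C1 every position of the new arene is blocked against the halogen used to dehydrogenate. The forward steps are a halogenation–dehydrohalogenation and a saponification–decarboxylation, both under conditions that leave aryl methyl ethers intact.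

**13 to 10 and 11 (key disconnection).** In each ring the bonds C1–C6 and C2–C3 are cut. This removes both rings and all sp3 centres in one operation and leaves the acyclic bis-enone 10 and two molecules of dimethyl malonate 11. The neighbouring cut, one ring at a time on a monomeric enone, is the literal precedent but would leave C5–C5' to be made between two crowded arenes. The forward reaction must give twofold conjugate addition at C6 and C6', then Claisen closure of each ethyl ketone on a malonate ester.

**10 to 9.** The C5–C5' bond is cut at the stage where both carbons are alkenyl carbons with only one large neighbour each, so 10 is the oxidative dimer of the α-stannyl enone 9. The neighbouring plan, oxidative dimerisation of 4 and twofold hydrometalation with both metals on the inner carbons, was set aside because the second addition would have to go against its steric bias. Here the tin is placed by the carbonyl group. The homocoupling must be faster than protodestannylation; retention of alkene geometry is welcome but not needed.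

**9 to 8 to 4 and 5.** The C–Sn and the cis C–H bond of 9 come from palladium-catalysed syn-hydrostannation of the alkynyl ketone 8, which puts tin α to the carbonyl. 8 is cut at the acyl–alkyne bond into the terminal alkyne 4 and N-methoxy-N-methylpropanamide 5, which supplies C3, C4 and the C3 methyl group.

**4 to 1 and 2.** The benzylic CH2–CH2 bond of 4 is cut into 2-methoxybenzyl chloride 1 and the three-carbon unit of propargyl bromide 2, used as allenylmagnesium bromide 3. All four building blocks (1, 2, 5, 11) are commercial.

## Roads not taken

**Alternative 1:** The cut is at the two CH2–aryl bonds of the side chains. Hydroboration of the 6,6'-divinyl biaryl A2 and twofold B-alkyl Suzuki coupling with 2-iodoanisole A3 would give the tetrabenzyl ether A1. Hydrogenolysis of A1 would give 18, so this road meets the chosen one before the last oxidation.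
- Merits: the sp3–sp2 coupling is reliable, the anisole rings enter late (useful for analogues), and there is neither tin nor a stereoisomer mixture.
- Weak points: A2 is itself a tetra-ortho-substituted biaryl with four protected phenols, so the hardest bond (C5–C5') is moved upstream and not solved. Benzylation and debenzylation add steps.
- Comparison: the key step of this road is more predictable than the twofold annulation. The chosen plan sets against it that C5–C5' is made between two small alkenyl carbons, that no protecting group is used, and that the route is eight steps long.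

**Alternative 2:** The cut removes three bonds of one ring (C1'–C6', C5'–C4', C4'–C3'). A Dötz benzannulation of the alkenyl chromium carbene A6 with the ring A aryl alkyne A5 and one CO ligand would give the biaryl A4 with ring B as a 4-methoxyphenol.
- Merits: oxygen is already in place at C1' and C4' of ring B, so no late C–H oxidation is needed, and the larger alkyne substituent is reliably placed next to the new phenol.
- Weak points: only one ring is made, so the hexasubstituted ring A of A5 must be built separately and the symmetry of the target is unused. An internal alkyne flanked by a 2,6-disubstituted aryl group reacts slowly with Fischer carbenes, and other cyclisation modes compete. Chromium is stoichiometric. The end game must turn five ring methyl ethers into two quinones and two free C2 hydroxyls while two anisole methyl ethers stay.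
- Comparison: this road fixes the oxygenation pattern more securely than a late oxidation of 18. The chosen plan is shorter, uses the symmetry, and never has to tell one methyl ether from another.

**Alternative 3:** The cut is at C4–C5 and C1–C6 of both rings. Twofold Diels–Alder addition of the 2-silyloxyfuran A9 to the conjugated diynedione A8, then opening of the oxygen bridges, would give the bis(hydroquinone monosilyl ether) A7.
- Merits: this is also two-directional and symmetric, and it delivers both rings at the hydroquinone oxidation level with the C2 oxygen in place. In ring construction it is at least as convergent as the chosen plan.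
- Weak points: silyloxyfurans usually add to alkynyl ketones as vinylogous Michael donors and give butenolides, not cycloadducts. The second cycloaddition has to occur next to a newly formed hexasubstituted ring. A8 has acidic CH2 groups between an aryl ring and an ynone and is prone to isomerise. A7 still needs both side-chain ketones reduced to CH2 and the C2 methyl ethers cleaved beside the anisole ethers.
- Comparison: the oxygenation is better solved here. The chosen plan sets against it a side chain at the correct oxidation level from the first step, no ether differentiation, and a key step modelled on a well-used monomer reaction.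

Key step: step 5

Assumption: the target is drawn without stereodescriptors, so the C5–C5' axis is made as the racemate and no stereocentre has to be set.
Assumption: the two trisubstituted alkenes of 10 are drawn (Z,Z), as expected from syn-hydrostannation and coupling with retention; either geometry serves, because both alkene carbons become sp3 in step 5.

## Route

Step 1
Reactants: 1 2-methoxybenzyl chloride; 2 propargyl bromide (3-bromoprop-1-yne)
Product: 4 4-(2-methoxyphenyl)but-1-yne, via allenylmagnesium bromide 3 (not isolated)
Conditions: 2, Mg, HgCl2 (cat.), Et2O, 0 °C; then 1, THF, 0 °C to reflux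
Reagents that add atoms: none
Why: Propargylation of a benzylic halide: the Grignard reagent from 2 exists as the allenyl species 3 and attacks the benzylic carbon through its γ-carbon (SE2'), which gives the homopropargyl arene.

Step 2
Reactants: 4 4-(2-methoxyphenyl)but-1-yne; 5 N-methoxy-N-methylpropanamide
Product: 8 7-(2-methoxyphenyl)hept-4-yn-3-one, via lithium acetylide 6 (not isolated), via lithium hemiaminal adduct 7 (not isolated)
Conditions: n-BuLi, THF, −78 °C; then 5, −78 to 0 °C; aq. HCl (1 M), 0 °C
Reagents that add atoms: none
Why: Weinreb ketone synthesis: the acetylide adds once to the amide, the chelated adduct 7 resists a second addition and collapses to the alkynyl ketone only on acidic work-up; the anisole is not lithiated at −78 °C.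

Step 3
Reactants: 8 7-(2-methoxyphenyl)hept-4-yn-3-one
Product: 9 (E)-7-(2-methoxyphenyl)-4-(tributylstannyl)hept-4-en-3-one
Conditions: Bu3SnH, Pd(PPh3)4 (cat.), THF, 0 °C to rt
Reagents that add atoms: tributyltin hydride, CCCC[SnH](CCCC)CCCC
Why: Palladium-catalysed syn-hydrostannation of an alkynyl ketone: hydride goes to the β-carbon and tin to the carbon α to the carbonyl, so H and Sn end up cis and the side chain cis to the acyl group.

Step 4
Reactants: 9 (E)-7-(2-methoxyphenyl)-4-(tributylstannyl)hept-4-en-3-one (two molecules)
Product: 10 (4Z,5Z)-4,5-bis[3-(2-methoxyphenyl)propylidene]octane-3,6-dione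
Conditions: Cu(NO3)2·3H2O, THF, rt
Reagents that add atoms: none
Why: Copper-mediated oxidative homocoupling of an alkenylstannane (tin-to-copper transmetalation, then coupling of two alkenylcopper units), a reaction established for carbonyl-conjugated alkenylstannanes; it forms C5–C5' while both carbons are small sp2 centres, and any loss of alkene geometry is harmless.

Step 5
Reactants: 10 (4Z,5Z)-4,5-bis[3-(2-methoxyphenyl)propylidene]octane-3,6-dione; 11 dimethyl malonate (two molecules)
Product: 13 5,5'-linked dimer of methyl 6-[2-(2-methoxyphenyl)ethyl]-3-methyl-2,4-dioxocyclohexane-1-carboxylate (stereoisomer and enol mixture), via bis-Michael tetraester 12 (not isolated)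
Conditions: dimethyl malonate 11 (excess), NaOCH3, CH3OH, 0 °C to rt, then reflux; aq. HCl, 0 °C
Reagents that add atoms: dimethyl malonate (the second of the two molecules of 11), COC(=O)CC(=O)OC
Why: Two molecules of 11 are consumed, one per enone: sodiomalonate, buffered by excess 11, adds 1,4 to the β-carbon C6 of each enone of 10 (C1–C6 and C1'–C6'), and kinetic protonation of the first adduct at C5 leaves the second enone intact for the second addition, which gives 12. On heating, each ethyl ketone is enolised towards its CH2 (C3), and this enolate attacks one ester of the neighbouring malonate (C2–C3) in a 6-(enolexo)-exo-trig Claisen (Dieckmann-type) closure that expels methoxide; both rings close in this mode, with loss of two molecules of methanol in all. The closest known reaction is the annulation of dimethyl malonate with hex-4-en-3-one and its homologues to methyl 3-methyl-2,4-dioxocyclohexane-1-carboxylates, of which each half of 10 is an α-substituted case. Immediate deprotonation of each new 2-methyl-1,3-dione at C3 makes the closures irreversible and draws the reversible Michael steps forward. The new sp3 centres at C1, C3, C5 and C6 of both rings are not controlled and need not be, because all become sp2 in step 6. The step needs 1,4- and not 1,2-addition, which the soft malonate anion secures, and six-membered Claisen closure and not a second Michael addition of C1 to C6', which would be a disfavoured 5-endo-trig closure. It also needs the mono-adduct not to tautomerise to a 2-ene-1,4-dione and 12 not to close to a cyclopentenone by aldol reaction between its two ketones; the low basicity of the malonate buffer during the addition stage, the loss of electrophilicity at C4 once the first ring sits as its enolate, and the irreversible Claisen step favour the wanted course.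

Step 6
Reactants: 13 5,5'-linked dimer of methyl 6-[2-(2-methoxyphenyl)ethyl]-3-methyl-2,4-dioxocyclohexane-1-carboxylate
Product: 16 5,5'-linked dimer of methyl 2,4-dihydroxy-6-[2-(2-methoxyphenyl)ethyl]-3-methylbenzoate, via bis(3-bromo dione) 14 (not isolated), via bis(1-bromo β-keto ester) 15 (not isolated)
Conditions: Br2 (1 equiv per ring), DMF, 0 °C; then 80 °C
Reagents that add atoms: none
Why: Halogenation–dehydrohalogenation aromatisation of a cyclohexane-1,3-dione: the dione enols take up bromine at C3 far faster than the anisole rings do, the HBr formed relays the halogen to the acidic β-keto ester carbon C1, and E2 loss of HBr across C1–C6 in warm DMF followed by enolisation gives the resorcylate. Every position of the new arene is substituted, so no nuclear bromination can follow.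

Step 7
Reactants: 16 5,5'-linked dimer of methyl 2,4-dihydroxy-6-[2-(2-methoxyphenyl)ethyl]-3-methylbenzoate
Product: 18 6,6'-bis[2-(2-methoxyphenyl)ethyl]-3,3'-dimethylbiphenyl-2,2',4,4'-tetrol, via bis(resorcylic acid) 17 (not isolated)
Conditions: KOH, H2O/CH3OH (degassed), reflux; then aq. HCl, 60 °C
Reagents that add atoms: none
Why: Saponification of the salicylate-type esters, then decarboxylation of the 2,4-dihydroxybenzoic acids, which lose CO2 readily by ipso-protonation at C1; aryl methyl ethers are inert to hydroxide, and air is excluded because the resorcinolate is easily oxidised.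

Step 8
Reactants: 18 6,6'-bis[2-(2-methoxyphenyl)ethyl]-3,3'-dimethylbiphenyl-2,2',4,4'-tetrol
Product: 19 4,4'-dihydroxy-2,2'-bis[2-(2-methoxyphenyl)ethyl]-5,5'-dimethyl-[1,1'-bi(cyclohexa-1,4-diene)]-3,3',6,6'-tetrone (target)
Conditions: (KSO3)2NO (Fremy's salt, excess), KH2PO4, H2O/acetone, rt
Reagents that add atoms: potassium nitrosodisulfonate, [K+].[K+].[O]N(S(=O)(=O)[O-])S(=O)(=O)[O-]
Why: Teuber oxidation: the nitroxyl radical abstracts the hydrogen of the C4 hydroxyl, a second equivalent adds at the free para position C1, and loss of imidodisulfonate gives the 1,4-quinone with the C2 hydroxyl retained; 2-methylresorcinols with a free 4-position are standard substrates, and anisole ethers are not touched.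

## Compound list

1 | 2-methoxybenzyl chloride | COc1ccccc1CCl | starting material
2 | propargyl bromide (3-bromoprop-1-yne) | C#CCBr | starting material
3 | allenylmagnesium bromide | C=C=C[Mg]Br | intermediate
4 | 4-(2-methoxyphenyl)but-1-yne | C#CCCc1ccccc1OC | intermediate
5 | N-methoxy-N-methylpropanamide | CCC(=O)N(C)OC | starting material
6 | lithium 4-(2-methoxyphenyl)but-1-yn-1-ide | [Li]C#CCCc1ccccc1OC | intermediate
7 | lithium 3-[methoxy(methyl)amino]-7-(2-methoxyphenyl)hept-4-yn-3-olate | CCC(O[Li])(C#CCCc1ccccc1OC)N(C)OC | intermediate
8 | 7-(2-methoxyphenyl)hept-4-yn-3-one | CCC(=O)C#CCCc1ccccc1OC | intermediate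
9 | (E)-7-(2-methoxyphenyl)-4-(tributylstannyl)hept-4-en-3-one | CCC(=O)/C(=C\CCc1ccccc1OC)[Sn](CCCC)(CCCC)CCCC | intermediate
10 | (4Z,5Z)-4,5-bis[3-(2-methoxyphenyl)propylidene]octane-3,6-dione | COc1ccccc1CC/C=C(/C(=C/CCc1ccccc1OC)C(=O)CC)C(=O)CC | intermediate
11 | dimethyl malonate | COC(=O)CC(=O)OC | starting material
12 | tetramethyl 2,2'-[1,8-bis(2-methoxyphenyl)-4,5-dipropanoyloctane-3,6-diyl]dipropanedioate (stereoisomer mixture) | CCC(=O)C(C(CCc1ccccc1OC)C(C(=O)OC)C(=O)OC)C(C(=O)CC)C(CCc1ccccc1OC)C(C(=O)OC)C(=O)OC | intermediate
13 | 5,5'-linked dimer of methyl 6-[2-(2-methoxyphenyl)ethyl]-3-methyl-2,4-dioxocyclohexane-1-carboxylate (stereoisomer and enol mixture) | COC(=O)C1C(=O)C(C)C(=O)C(C1CCc1ccccc1OC)C1C(CCc2ccccc2OC)C(C(=O)OC)C(=O)C(C)C1=O | intermediate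
14 | 5,5'-linked dimer of methyl 3-bromo-6-[2-(2-methoxyphenyl)ethyl]-3-methyl-2,4-dioxocyclohexane-1-carboxylate (stereoisomer mixture) | COC(=O)C1C(=O)C(C)(Br)C(=O)C(C1CCc1ccccc1OC)C1C(CCc2ccccc2OC)C(C(=O)OC)C(=O)C(C)(Br)C1=O | intermediate
15 | 5,5'-linked dimer of methyl 1-bromo-6-[2-(2-methoxyphenyl)ethyl]-3-methyl-2,4-dioxocyclohexane-1-carboxylate (stereoisomer mixture) | COC(=O)C1(Br)C(=O)C(C)C(=O)C(C1CCc1ccccc1OC)C1C(CCc2ccccc2OC)C(Br)(C(=O)OC)C(=O)C(C)C1=O | intermediate
16 | 5,5'-linked dimer of methyl 2,4-dihydroxy-6-[2-(2-methoxyphenyl)ethyl]-3-methylbenzoate | COC(=O)c1c(O)c(C)c(O)c(c1CCc1ccccc1OC)-c1c(CCc2ccccc2OC)c(C(=O)OC)c(O)c(C)c1O | intermediate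
17 | 5,5'-linked dimer of 2,4-dihydroxy-6-[2-(2-methoxyphenyl)ethyl]-3-methylbenzoic acid | OC(=O)c1c(O)c(C)c(O)c(c1CCc1ccccc1OC)-c1c(CCc2ccccc2OC)c(C(=O)O)c(O)c(C)c1O | intermediate
18 | 6,6'-bis[2-(2-methoxyphenyl)ethyl]-3,3'-dimethylbiphenyl-2,2',4,4'-tetrol | COc1ccccc1CCc1cc(O)c(C)c(O)c1-c1c(O)c(C)c(O)cc1CCc1ccccc1OC | intermediate
19 | 4,4'-dihydroxy-2,2'-bis[2-(2-methoxyphenyl)ethyl]-5,5'-dimethyl-[1,1'-bi(cyclohexa-1,4-diene)]-3,3',6,6'-tetrone (racemic at the axis) | COc1ccccc1CCC1=C(C2=C(CCc3ccccc3OC)C(=O)C(O)=C(C)C2=O)C(=O)C(C)=C(O)C1=O | target

## Step count and risks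

Total: 8 steps. Longest linear sequence: 8 steps (1 and 2 to 19); the route is linear, with 5 and 11 entering in steps 2 and 5.

**Step 5 (key step).** The twofold annulation on a cross-conjugated bis-enone has no direct precedent. The likely failures are base-induced shift of the remaining C5'=C6' bond of the mono-adduct into the C5–C5' position (which leaves a tetrasubstituted 2-ene-1,4-dione that can no longer accept malonate at C6'), aldol closure of the two ketones of 12 to a cyclopentenone, and slow second addition next to the first, now branched, centre. The fallback sets out from 9 and returns at 16; it builds one ring at a time and makes C5–C5' last. Protodestannylation of 9 (HCl, CH2Cl2) would give (Z)-7-(2-methoxyphenyl)hept-4-en-3-one F1, which is annulated with 11 and NaOCH3, the direct homologue of the known monomer reaction, to methyl 6-[2-(2-methoxyphenyl)ethyl]-3-methyl-2,4-dioxocyclohexane-1-carboxylate F2. Aromatisation of F2 with one equivalent of Br2 in DMF would give methyl 2,4-dihydroxy-6-[2-(2-methoxyphenyl)ethyl]-3-methylbenzoate F3, and oxidative phenol coupling of F3 (FeCl3 on silica gel) at C5, the only free position of the resorcylate ring and para to the C2 hydroxyl, would give 16. This fallback gives up forming the hindered bond at the alkenyl stage.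

**Step 4.** Protodestannylation of the α-stannyl enone by the hydrated, Lewis-acidic copper salt may outrun transmetalation, which would return the simple enone instead of the dimer. The fallback sets out from 9 and returns at 10: half of 9 is treated with I2 (CH2Cl2, 0 °C) to give (E)-4-iodo-7-(2-methoxyphenyl)hept-4-en-3-one F4, and F4 is joined to the other half of 9 by Stille cross-coupling (Pd(PPh3)4, CuI, DMF), a standard reaction of α-iodoenones.

**Step 6.** Electrophilic bromination of the anisole rings by bromine released from 14, incomplete dehydrobromination of the second ring, or HBr-induced loss of the ester before the ring is aromatic may occur. The fallback sets out from 13 and returns at 18; it reverses the order of events and avoids halogen. Saponification of 13 and decarboxylation of the β-keto acid (aq. NaOH, then HCl, warm) would give 6,6'-bis[2-(2-methoxyphenyl)ethyl]-3,3'-dimethyl-[1,1'-bi(cyclohexane)]-2,2',4,4'-tetrone F5, and dehydrogenation of F5 over Pd/C in a high-boiling solvent, a known route from 2-alkylcyclohexane-1,3-diones to 2-alkylresorcinols, would give 18.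

**Step 8.** Poor solubility of 18 in the aqueous medium and the hindered C1–H may lead to oxidation of only one ring or to radical coupling of phenoxyl intermediates. The fallback sets out from 18 and returns at 19 by the classical nitrogen route. Nitrosation at the only free position C1 (NaNO2, AcOH/H2O, 0 °C) would give 6,6'-bis[2-(2-methoxyphenyl)ethyl]-3,3'-dimethyl-5,5'-dinitrosobiphenyl-2,2',4,4'-tetrol F6, reduction (Na2S2O4) would give 5,5'-diamino-6,6'-bis[2-(2-methoxyphenyl)ethyl]-3,3'-dimethylbiphenyl-2,2',4,4'-tetrol F7, and oxidation of the para-aminophenol units of F7 with hydrolysis of the quinone imine (FeCl3, aq. HCl) would give 19.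

**Step 1.** The propargyl/allenyl Grignard reagent can also react through its α-carbon, which would give the allenic isomer, and the benzylic chloride can undergo Wurtz-type homocoupling. The fallback sets out from 1 and returns at 4: 1 is alkylated with lithiated 1-(trimethylsilyl)propyne (n-BuLi, THF, −78 °C) to [4-(2-methoxyphenyl)but-1-yn-1-yl]trimethylsilane F8, and the silyl group of F8 is removed with K2CO3 in CH3OH.

## Further compounds

F1 | step 5 | (Z)-7-(2-methoxyphenyl)hept-4-en-3-one | CCC(=O)/C=C\CCc1ccccc1OC
F2 | step 5 | methyl 6-[2-(2-methoxyphenyl)ethyl]-3-methyl-2,4-dioxocyclohexane-1-carboxylate (stereoisomer mixture) | COC(=O)C1C(=O)C(C)C(=O)CC1CCc1ccccc1OC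
F3 | step 5 | methyl 2,4-dihydroxy-6-[2-(2-methoxyphenyl)ethyl]-3-methylbenzoate | COC(=O)c1c(O)c(C)c(O)cc1CCc1ccccc1OC
F4 | step 4 | (E)-4-iodo-7-(2-methoxyphenyl)hept-4-en-3-one | CCC(=O)/C(I)=C\CCc1ccccc1OC
F5 | step 6 | 6,6'-bis[2-(2-methoxyphenyl)ethyl]-3,3'-dimethyl-[1,1'-bi(cyclohexane)]-2,2',4,4'-tetrone (stereoisomer mixture) | COc1ccccc1CCC1CC(=O)C(C)C(=O)C1C1C(CCc2ccccc2OC)CC(=O)C(C)C1=O
F6 | step 8 | 6,6'-bis[2-(2-methoxyphenyl)ethyl]-3,3'-dimethyl-5,5'-dinitrosobiphenyl-2,2',4,4'-tetrol | COc1ccccc1CCc1c(N=O)c(O)c(C)c(O)c1-c1c(O)c(C)c(O)c(N=O)c1CCc1ccccc1OC
F7 | step 8 | 5,5'-diamino-6,6'-bis[2-(2-methoxyphenyl)ethyl]-3,3'-dimethylbiphenyl-2,2',4,4'-tetrol | COc1ccccc1CCc1c(N)c(O)c(C)c(O)c1-c1c(O)c(C)c(O)c(N)c1CCc1ccccc1OC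
F8 | step 1 | [4-(2-methoxyphenyl)but-1-yn-1-yl]trimethylsilane | COc1ccccc1CCC#C[Si](C)(C)C
A1 | alternative 1 | 2,2',4,4'-tetrakis(benzyloxy)-6,6'-bis[2-(2-methoxyphenyl)ethyl]-3,3'-dimethylbiphenyl | COc1ccccc1CCc1cc(OCc2ccccc2)c(C)c(OCc2ccccc2)c1-c1c(OCc2ccccc2)c(C)c(OCc2ccccc2)cc1CCc1ccccc1OC
A2 | alternative 1 | 2,2',4,4'-tetrakis(benzyloxy)-3,3'-dimethyl-6,6'-divinylbiphenyl | C=Cc1cc(OCc2ccccc2)c(C)c(OCc2ccccc2)c1-c1c(OCc2ccccc2)c(C)c(OCc2ccccc2)cc1C=C
A3 | alternative 1 | 2-iodoanisole | COc1ccccc1I
A4 | alternative 2 | 3,4-dimethoxy-5-[2-(2-methoxyphenyl)ethyl]-2-methyl-6-{2,4,5-trimethoxy-3-methyl-6-[2-(2-methoxyphenyl)ethyl]phenyl}phenol (biaryl with ring B as a 4-methoxyphenol) | COc1ccccc1CCc1c(OC)c(OC)c(C)c(O)c1-c1c(OC)c(C)c(OC)c(OC)c1CCc1ccccc1OC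
A5 | alternative 2 | 1,2,4-trimethoxy-5-[4-(2-methoxyphenyl)but-1-yn-1-yl]-6-[2-(2-methoxyphenyl)ethyl]-3-methylbenzene | COc1ccccc1CCC#Cc1c(OC)c(C)c(OC)c(OC)c1CCc1ccccc1OC
A6 | alternative 2 | pentacarbonyl[methoxy(1-methoxyprop-1-en-1-yl)carbene]chromium (alkene geometry not specified) | CC=C(OC)C(OC)=[Cr].[C-]#[O+].[C-]#[O+].[C-]#[O+].[C-]#[O+].[C-]#[O+]
A7 | alternative 3 | 6,6'-bis[(2-methoxyphenyl)acetyl] bis(hydroquinone mono-tert-butyldimethylsilyl ether) | COc1ccccc1CC(=O)c1c(O[Si](C)(C)C(C)(C)C)c(OC)c(C)c(O)c1-c1c(O)c(C)c(OC)c(O[Si](C)(C)C(C)(C)C)c1C(=O)Cc1ccccc1OC
A8 | alternative 3 | 1,8-bis(2-methoxyphenyl)octa-3,5-diyne-2,7-dione | COc1ccccc1CC(=O)C#CC#CC(=O)Cc1ccccc1OC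
A9 | alternative 3 | tert-butyl[(3-methoxy-4-methylfuran-2-yl)oxy]dimethylsilane | COc1c(C)coc1O[Si](C)(C)C(C)(C)C
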